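**Strategy.** The cyclohexanone is opened at its C(=O)–CH2 bond. The remaining triad, carbonyl carbon–C(CH3)2–ring CH, is C1–C6–C5 of (S)-carvone after α′-dimethylation, so the stereocentre is bought. The carvone ring is unzipped at C1–C2 (C2–C4 become the side chain). A formaldehyde ene reaction turns the isopropenyl group into the exocyclic methylene carrying a CH2CH2I arm. In the key step, iodine–lithium exchange at the arm's terminal CH2 and 6-exo attack on the non-enolisable ester carbon next to the quaternary centre build the 2,2-dimethyl-4-methylidenecyclohexanone in one operation from an acyclic iodo ester.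

Key step: step 8

Remark 1: Carvone numbering is used for 1–5 (C1 carbonyl, C2 methyl-bearing alkene carbon, C5 stereocentre, C6 α′-CH2). The ring CH is never touched; its descriptor changes from S (1, 2) to R (3 onwards) only because the new C(CH3)2 carbon overtakes the propenyl carbon in CIP priority.

Remark 2: 4-Hydroxy-5-methylcoumarin is assumed not to be a stock chemical and is made in step 9.

**Step 1**
Reactants: 1 (S)-carvone [(5S)-2-methyl-5-(prop-1-en-2-yl)cyclohex-2-en-1-one]
Product: 3 (5R)-2,6,6-trimethyl-5-(prop-1-en-2-yl)cyclohex-2-en-1-one (6,6-dimethylcarvone), via 6-methylcarvone 2 (not isolated)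
Conditions: LDA (1.1 equiv), THF, −78 °C, then MeI; LDA (1.2 equiv), −78 °C, then MeI, −78 °C → rt
Reagents that add atoms: iodomethane, CI
Why: Kinetic deprotonation of the enone with LDA takes place at the α′ carbon (C6), and two successive enolate C-methylations (ketone α-alkylation) should install the gem-dimethyl group while the non-enolisable C5 stereocentre is retained.

**Step 2**
Reactants: 3 (5R)-2,6,6-trimethyl-5-(prop-1-en-2-yl)cyclohex-2-en-1-one
Product: 5 (2RS,5R)-2-hydroxy-2,6,6-trimethyl-5-(prop-1-en-2-yl)cyclohexan-1-one, via potassium enolate 4 (not isolated)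
Conditions: K-Selectride (1.1 equiv), THF, −78 °C; then (±)-2-(phenylsulfonyl)-3-phenyloxaziridine (1.5 equiv), −78 → −20 °C; H2O
Reagents that add atoms: 2-(phenylsulfonyl)-3-phenyloxaziridine (Davis reagent), O=S(=O)(c1ccccc1)N1OC1c1ccccc1
Why: The β-unsubstituted, carbonyl-hindered cyclohexenone should undergo 1,4-hydride addition (Selectride conjugate reduction) to a regiodefined tetrasubstituted enolate, which is hydroxylated at C2 by the N-sulfonyloxaziridine (Davis oxidation); the new carbinol centre forms as a mixture that does not matter because it is destroyed in step 3.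

**Step 3**
Reactants: 5 (2RS,5R)-2-hydroxy-2,6,6-trimethyl-5-(prop-1-en-2-yl)cyclohexan-1-one
Product: 6 methyl (3R)-2,2-dimethyl-6-oxo-3-(prop-1-en-2-yl)heptanoate
Conditions: Pb(OAc)4 (1.2 equiv), MeOH–benzene 1:1, 0 °C → rt
Reagents that add atoms: methanol, CO
Why: Criegee-type oxidative cleavage of the α-ketol in methanol should break the C1–C2 bond, releasing the carbonyl carbon as the methyl ester next to the quaternary carbon and the carbinol carbon as the methyl ketone, with the alkene and the stereocentre untouched.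

**Step 4**
Reactants: 6 methyl (3R)-2,2-dimethyl-6-oxo-3-(prop-1-en-2-yl)heptanoate
Product: 8 methyl (3R)-2,2-dimethyl-3-(prop-1-en-2-yl)hept-6-ynoate, via enol phosphate 7 (not isolated)
Conditions: LDA (1.1 equiv), THF, −78 °C; ClP(O)(OEt)2, −78 °C → rt; then LDA (2.3 equiv), −78 °C → rt; H2O
Reagents that add atoms: none
Why: The Negishi methyl ketone to terminal alkyne conversion (kinetic enolate O-phosphorylation, then base-induced β-elimination of diethyl phosphate) should work because the ester has no α-hydrogen, and it removes the ketone before Lewis-acid and organolithium chemistry.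

**Step 5**
Reactants: 8 methyl (3R)-2,2-dimethyl-3-(prop-1-en-2-yl)hept-6-ynoate
Product: 9 methyl (3R)-3-(4-hydroxybut-1-en-2-yl)-2,2-dimethylhept-6-ynoate
Conditions: (CH2O)n (1.2 equiv), Me2AlCl (2.5 equiv), CH2Cl2, −78 → 0 °C; aq. work-up
Reagents that add atoms: formaldehyde (from paraformaldehyde), C=O
Why: The Me2AlCl-promoted carbonyl-ene reaction of formaldehyde with the 1,1-disubstituted propenyl group forms the C–C bond at the terminal CH2 and moves the double bond to the former methyl, giving the exocyclic methylene and the CH2CH2OH arm in one step; the terminal alkyne is far less nucleophilic and the ester only binds extra Lewis acid.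

**Step 6**
Reactants: 9 methyl (3R)-3-(4-hydroxybut-1-en-2-yl)-2,2-dimethylhept-6-ynoate
Product: 10 methyl (3R)-3-(4-iodobut-1-en-2-yl)-2,2-dimethylhept-6-ynoate
Conditions: I2, PPh3, imidazole, CH2Cl2, 0 °C → rt
Reagents that add atoms: iodine, II
Why: Appel-type iodination of the only hydroxyl group proceeds by SN2 at a primary carbon under neutral conditions that do not isomerise the 1,1-disubstituted alkene.

**Step 7**
Reactants: 10 methyl (3R)-3-(4-iodobut-1-en-2-yl)-2,2-dimethylhept-6-ynoate
Product: 12 methyl (3R,6E)-8-hydroxy-3-(4-iodobut-1-en-2-yl)-2,2,6-trimethyloct-6-enoate, via alkenylalane 11 (not isolated)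
Conditions: AlMe3 (3 equiv), Cp2ZrCl2 (0.25 equiv), CH2Cl2, 0 °C → rt; then (CH2O)n, THF, 0 °C → rt; aq. work-up
Reagents that add atoms: trimethylaluminium, C[Al](C)C; formaldehyde (from paraformaldehyde), C=O
Why: Negishi zirconium-catalysed methylalumination adds methyl and aluminium syn across the terminal alkyne with methyl at the internal carbon, which fixes the E trisubstituted alkene, and the alkenylalane is hydroxymethylated with retention; the hindered ester, the primary iodide and the 1,1-disubstituted alkene should be inert.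

**Step 8**
Reactants: 12 methyl (3R,6E)-8-hydroxy-3-(4-iodobut-1-en-2-yl)-2,2,6-trimethyloct-6-enoate
Product: 14 (3R)-3-[(3E)-5-hydroxy-3-methylpent-3-en-1-yl]-2,2-dimethyl-4-methylidenecyclohexan-1-one, via C-lithio lithium alkoxide 13 (not isolated)
Conditions: MeLi (1.0 equiv), Et2O, −78 °C; then t-BuLi (2.1 equiv), Et2O–pentane, −78 → 0 °C; H2O
Reagents that add atoms: none
Why: After MeLi has capped the hydroxyl as its lithium alkoxide, lithium–iodine exchange at the primary iodide gives a homoallylic alkyllithium whose CH2 adds to the ester carbonyl, and the tetrahedral lithium hemiketal loses methoxide on warming to give the ketone. The closest known reaction type is the lithium–halogen-exchange-initiated intramolecular acylation of ω-iodo esters (Parham-type anionic cyclisation). The six-membered ring closes in the 6-exo-trig mode, helped by the gem-dimethyl (Thorpe–Ingold) effect. No stereocentre is formed, and the ring CH from carvone carries no acidic hydrogen and is not touched. The step needs exchange to outrun attack of t-BuLi on the ester and needs the ketone to survive: the ester is neopentyl-like and non-enolisable, exchange of a primary iodide is complete within minutes at −78 °C, and the product is shielded by the adjacent quaternary carbon and held as the tetrahedral intermediate until the base is consumed. The exocyclic methylene should not migrate because no acid is present.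

**Step 9**
Reactants: 15 1-(2-hydroxy-6-methylphenyl)ethan-1-one
Product: 17 4-hydroxy-5-methyl-2H-chromen-2-one, via β-keto ester 16 (not isolated)
Conditions: NaH (3 equiv), diethyl carbonate, toluene, 110 °C; then aq. HCl
Reagents that add atoms: diethyl carbonate, CCOC(=O)OCC
Why: Claisen-type C-acylation of the acetophenone enolate by diethyl carbonate followed by lactonisation onto the phenoxide is the standard 4-hydroxycoumarin synthesis and places the methyl group at C5.

**Step 10**
Reactants: 14 (3R)-3-[(3E)-5-hydroxy-3-methylpent-3-en-1-yl]-2,2-dimethyl-4-methylidenecyclohexan-1-one; 17 4-hydroxy-5-methyl-2H-chromen-2-one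
Product: 18 4-{[(2E)-5-[(1R)-2,2-dimethyl-6-methylidene-3-oxocyclohexyl]-3-methylpent-2-en-1-yl]oxy}-5-methyl-2H-chromen-2-one
Conditions: PPh3, DIAD, THF, 0 °C → rt
Reagents that add atoms: none
Why: In the Mitsunobu etherification the acidic 4-hydroxycoumarin (pKa about 4–5) should be O-alkylated by the primary allylic alkoxyphosphonium ion by SN2 at CH2, so the E alkene, the ketone and the stereocentre are unchanged.

**Compound list**

1 | (S)-carvone, (5S)-2-methyl-5-(prop-1-en-2-yl)cyclohex-2-en-1-one | CC(=C)[C@H]1CC=C(C)C(=O)C1 | starting material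
2 | 6-methylcarvone, (5S)-2,6-dimethyl-5-(prop-1-en-2-yl)cyclohex-2-en-1-one (C6 epimers, not isolated) | CC(=C)[C@H]1CC=C(C)C(=O)C1C | intermediate
3 | (5R)-2,6,6-trimethyl-5-(prop-1-en-2-yl)cyclohex-2-en-1-one (6,6-dimethylcarvone) | CC(=C)[C@H]1CC=C(C)C(=O)C1(C)C | intermediate
4 | potassium enolate, potassium (5R)-2,6,6-trimethyl-5-(prop-1-en-2-yl)cyclohex-1-en-1-olate (not isolated) | CC(=C)[C@H]1CCC(C)=C([O-])C1(C)C.[K+] | intermediate
5 | (2RS,5R)-2-hydroxy-2,6,6-trimethyl-5-(prop-1-en-2-yl)cyclohexan-1-one | CC(=C)[C@H]1CCC(C)(O)C(=O)C1(C)C | intermediate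
6 | methyl (3R)-2,2-dimethyl-6-oxo-3-(prop-1-en-2-yl)heptanoate | COC(=O)C(C)(C)[C@@H](C(C)=C)CCC(C)=O | intermediate
7 | enol phosphate, methyl (3R)-6-[(diethoxyphosphoryl)oxy]-2,2-dimethyl-3-(prop-1-en-2-yl)hept-6-enoate (not isolated) | COC(=O)C(C)(C)[C@@H](C(C)=C)CCC(=C)OP(=O)(OCC)OCC | intermediate
8 | methyl (3R)-2,2-dimethyl-3-(prop-1-en-2-yl)hept-6-ynoate | COC(=O)C(C)(C)[C@@H](C(C)=C)CCC#C | intermediate
9 | methyl (3R)-3-(4-hydroxybut-1-en-2-yl)-2,2-dimethylhept-6-ynoate | COC(=O)C(C)(C)[C@@H](C(=C)CCO)CCC#C | intermediate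
10 | methyl (3R)-3-(4-iodobut-1-en-2-yl)-2,2-dimethylhept-6-ynoate | COC(=O)C(C)(C)[C@@H](C(=C)CCI)CCC#C | intermediate
11 | alkenylalane, methyl (3R,6E)-7-(dimethylalumanyl)-3-(4-iodobut-1-en-2-yl)-2,2,6-trimethylhept-6-enoate (not isolated) | COC(=O)C(C)(C)[C@@H](C(=C)CCI)CC/C(C)=C/[Al](C)C | intermediate
12 | methyl (3R,6E)-8-hydroxy-3-(4-iodobut-1-en-2-yl)-2,2,6-trimethyloct-6-enoate | COC(=O)C(C)(C)[C@@H](C(=C)CCI)CC/C(C)=C/CO | intermediate
13 | C-lithio lithium alkoxide, methyl (3R,6E)-3-(4-lithiobut-1-en-2-yl)-8-(lithiooxy)-2,2,6-trimethyloct-6-enoate (not isolated) | COC(=O)C(C)(C)[C@@H](C(=C)CC[Li])CC/C(C)=C/CO[Li] | intermediate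
14 | (3R)-3-[(3E)-5-hydroxy-3-methylpent-3-en-1-yl]-2,2-dimethyl-4-methylidenecyclohexan-1-one | C=C1CCC(=O)C(C)(C)[C@@H]1CC/C(C)=C/CO | intermediate
15 | 1-(2-hydroxy-6-methylphenyl)ethan-1-one | CC(=O)c1c(C)cccc1O | starting material
16 | β-keto ester, ethyl 3-(2-hydroxy-6-methylphenyl)-3-oxopropanoate (as sodium salt, not isolated) | CCOC(=O)CC(=O)c1c(C)cccc1O | intermediate
17 | 4-hydroxy-5-methyl-2H-chromen-2-one | Cc1cccc2oc(=O)cc(O)c12 | intermediate
18 | 4-{[(2E)-5-[(1R)-2,2-dimethyl-6-methylidene-3-oxocyclohexyl]-3-methylpent-2-en-1-yl]oxy}-5-methyl-2H-chromen-2-one | C=C1CCC(=O)C(C)(C)[C@@H]1CC/C(C)=C/COc1cc(=O)oc2cccc(C)c12 | target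

**Step count.** Total: 10 steps. Longest linear sequence: 9 steps (steps 1–8 and 10).

**Steps most likely to fail**

Step 8. Proton transfer to, or elimination from, the organolithium may compete with ring closure, and the liberated ketone may suffer a second addition. The fallback forms the same bond with a stabilised carbanion and sets out from 12. Displacement of iodide with sodium benzenesulfinate (DMF, rt) should give methyl (3R,6E)-8-hydroxy-2,2,6-trimethyl-3-[4-(phenylsulfonyl)but-1-en-2-yl]oct-6-enoate F1. LDA (3.2 equiv, THF, −78 → 0 °C) should then close the ring by Dieckmann-type acylation of the α-sulfonyl carbanion, giving (3R)-3-[(3E)-5-hydroxy-3-methylpent-3-en-1-yl]-2,2-dimethyl-4-methylidene-6-(phenylsulfonyl)cyclohexan-1-one F2; its enolate cannot react further. Reductive desulfonylation with SmI2 (THF–MeOH, −78 °C) returns to the route at 14.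

Step 7. The Lewis-acidic aluminium and zirconium species may attack the ester or ionise the iodide, and capture of the alkenylalane by formaldehyde may be incomplete. The fallback avoids the alkyne and sets out from 6, bypassing steps 4–7. Horner–Wadsworth–Emmons olefination of the methyl ketone (triethyl phosphonoacetate, NaH, THF, E isomer separated by chromatography) should give 1-ethyl 8-methyl (2E,6R)-3,7,7-trimethyl-6-(prop-1-en-2-yl)oct-2-enedioate F3. The formaldehyde ene reaction (Me2AlCl, (CH2O)n; the enoate alkene is electron-poor and inert) should give 1-ethyl 8-methyl (2E,6R)-6-(4-hydroxybut-1-en-2-yl)-3,7,7-trimethyloct-2-enedioate F4. Iodination (I2, PPh3, imidazole) should give 1-ethyl 8-methyl (2E,6R)-6-(4-iodobut-1-en-2-yl)-3,7,7-trimethyloct-2-enedioate F5. DIBAL-H (2.2 equiv, CH2Cl2, −78 °C) should reduce only the unhindered conjugated ethyl ester and return to the route at 12.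

Step 10. The ambident coumarin may be alkylated at C3 or at the lactone oxygen instead of O4, and the peri methyl group makes this more likely. The fallback reverses the polarity and sets out from 17. POCl3 (BnEt3NCl, MeCN, reflux) should give 4-chloro-5-methyl-2H-chromen-2-one F6. The sodium alkoxide of 14 (NaH, THF, 0 °C) should then displace chloride at C4 by addition–elimination, which fixes the site of the ether bond and returns to the route at 18.

**Further compounds**

F1 | step 8 | methyl (3R,6E)-8-hydroxy-2,2,6-trimethyl-3-[4-(phenylsulfonyl)but-1-en-2-yl]oct-6-enoate | COC(=O)C(C)(C)[C@@H](C(=C)CCS(=O)(=O)c1ccccc1)CC/C(C)=C/CO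
F2 | step 8 | (3R)-3-[(3E)-5-hydroxy-3-methylpent-3-en-1-yl]-2,2-dimethyl-4-methylidene-6-(phenylsulfonyl)cyclohexan-1-one (C6 epimers) | C=C1CC(S(=O)(=O)c2ccccc2)C(=O)C(C)(C)[C@@H]1CC/C(C)=C/CO
F3 | step 7 | 1-ethyl 8-methyl (2E,6R)-3,7,7-trimethyl-6-(prop-1-en-2-yl)oct-2-enedioate | COC(=O)C(C)(C)[C@@H](C(C)=C)CC/C(C)=C/C(=O)OCC
F4 | step 7 | 1-ethyl 8-methyl (2E,6R)-6-(4-hydroxybut-1-en-2-yl)-3,7,7-trimethyloct-2-enedioate | COC(=O)C(C)(C)[C@@H](C(=C)CCO)CC/C(C)=C/C(=O)OCC
F5 | step 7 | 1-ethyl 8-methyl (2E,6R)-6-(4-iodobut-1-en-2-yl)-3,7,7-trimethyloct-2-enedioate | COC(=O)C(C)(C)[C@@H](C(=C)CCI)CC/C(C)=C/C(=O)OCC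
F6 | step 10 | 4-chloro-5-methyl-2H-chromen-2-one | Cc1cccc2oc(=O)cc(Cl)c12
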